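**Plan**
- Cuts, in retrosynthetic order: the two O–Si bonds; the CH–CH single bond in the middle of the polyene (Stille), giving a ring A C16 bromodienyne and a butenolide dienylstannane; in the bromodienyne, the C–CH3 bond and the next CH–CH bond of the alkene beside the ring A alkyne; in the stannane, the CH=CH(Sn) alkene, the bond from the butenolide α-carbon to the ring B vinyl group, and the lactone C–O and alkyne C–C bonds.
- Forward: both six-membered carbocycles come from actinol. Ring A is taken to its buta-1,3-diyne and on to the bromodienyne. Ring B gains its oxirane by epoxidation and becomes a vinylstannane. The butenolide closes by 5-exo-dig lactonisation, is joined to ring B and given its stannyl diene, and the two halves are united last.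
- Enabling feature: cyclohexene ring A carries a C≡C whose far carbon bears the C(CH3)=CH unit. This methyl-substituted trisubstituted alkene flanked by an alkyne is what a terminal C≡C–C≡C–H on ring A becomes when CH3 and a metal add syn across its end.
- Stereochemistry: both carbinol centres come from (4R,6R)-actinol and the two oxirane centres from a Sharpless epoxidation. Alkene geometries come from syn carbometalation, (E)-BrCH=CHI, syn hydrostannation, anti oxymetalation (Z ylidene), E-selective chromium olefination and stereoretentive couplings.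

Key step: step 7

Assumption: (2E)-3-methylpent-2-en-4-yn-1-ol is taken as purchasable in isomerically pure form.

**Route**

Step 1
Reactants: 1 (4R,6R)-4-hydroxy-2,2,6-trimethylcyclohexan-1-one (actinol)
Product: 2 (4R,6R)-4-[(tert-butyldimethylsilyl)oxy]-2,2,6-trimethylcyclohexan-1-one
Conditions: TBSCl, imidazole, DMF, rt
Reagents that add atoms: tert-butyldimethylsilyl chloride, CC(C)(C)[Si](C)(C)Cl
Why: Imidazole-promoted O-silylation of the only hydroxyl gives a silyl ether that should survive all later base, organometallic and palladium steps; no stereocentre is touched.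

Step 2
Reactants: 2 (4R,6R)-4-[(tert-butyldimethylsilyl)oxy]-2,2,6-trimethylcyclohexan-1-one
Product: 4 (4R)-4-[(tert-butyldimethylsilyl)oxy]-2,6,6-trimethylcyclohex-1-en-1-yl trifluoromethanesulfonate, via lithium enolate 3 (not isolated)
Conditions: LiN(iPr)2, THF, −78 °C; then PhNTf2, −78 °C → rt
Reagents that add atoms: N-phenylbis(trifluoromethanesulfonimide), O=S(=O)(N(c1ccccc1)S(=O)(=O)C(F)(F)F)C(F)(F)F
Why: Enol triflate formation: only C6 has an α-hydrogen (C2 is quaternary), so deprotonation and O-sulfonylation can give only the tetrasubstituted ring alkene; the C6 centre is erased on purpose and the carbinol centre is untouched.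

Step 3
Reactants: 5 1,4-bis(trimethylsilyl)buta-1,3-diyne
Product: 7 buta-1,3-diyn-1-yl(trimethyl)silane, via lithium trimethylsilylbutadiynide 6 (not isolated)
Conditions: MeLi·LiBr (1 equiv), Et2O, rt; then H2O, 0 °C
Reagents that add atoms: none
Why: Nucleophilic desilylation: one equivalent of methyllithium cleaves a single C–Si bond because the diynide anion formed is deactivated towards a second attack, and protonation gives the mono-capped diyne, to be used as a solution.

Step 4
Reactants: 4 (4R)-4-[(tert-butyldimethylsilyl)oxy]-2,6,6-trimethylcyclohex-1-en-1-yl trifluoromethanesulfonate; 7 buta-1,3-diyn-1-yl(trimethyl)silane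
Product: 8 tert-butyldimethyl{[(1R)-3,5,5-trimethyl-4-[4-(trimethylsilyl)buta-1,3-diyn-1-yl]cyclohex-3-en-1-yl]oxy}silane
Conditions: Pd(PPh3)4 (cat.), CuI (cat.), iPr2NH, THF, rt
Reagents that add atoms: none
Why: Sonogashira coupling of the alkenyl triflate with the terminal alkyne; the trimethylsilyl cap keeps the diyne from reacting at both ends.

Step 5
Reactants: 8 tert-butyldimethyl{[(1R)-3,5,5-trimethyl-4-[4-(trimethylsilyl)buta-1,3-diyn-1-yl]cyclohex-3-en-1-yl]oxy}silane
Product: 9 {[(1R)-4-(buta-1,3-diyn-1-yl)-3,5,5-trimethylcyclohex-3-en-1-yl]oxy}(tert-butyl)dimethylsilane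
Conditions: K2CO3 (cat.), MeOH/THF, 0 °C
Reagents that add atoms: none
Why: Carbonate-catalysed methanolysis of the alkynyl C–Si bond (protodesilylation) is far faster than cleavage of the secondary alkyl TBS ether; the terminal diyne should be used at once.

Step 6
Reactants: 10 acetylene
Product: 11 (E)-1-bromo-2-iodoethene
Conditions: IBr, 48% aq. HBr, 0 °C
Reagents that add atoms: iodine monobromide, BrI
Why: Electrophilic anti addition of I–Br across acetylene (iodonium opened by bromide) gives the E dihaloethene.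

Step 7
Reactants: 9 {[(1R)-4-(buta-1,3-diyn-1-yl)-3,5,5-trimethylcyclohex-3-en-1-yl]oxy}(tert-butyl)dimethylsilane; 12 trimethylaluminium; 11 (E)-1-bromo-2-iodoethene
Product: 14 {[(1R)-4-[(3E,5E)-6-bromo-3-methylhexa-3,5-dien-1-yn-1-yl]-3,5,5-trimethylcyclohex-3-en-1-yl]oxy}(tert-butyl)dimethylsilane, via (E)-alkenyldimethylalane 13 (not isolated)
Conditions: AlMe3, Cp2ZrCl2 (cat.), (CH2Cl)2, 0 °C → rt; volatiles removed in vacuo; then 11 (excess), Pd(PPh3)4 (cat.), ZnCl2 (cat.), THF, rt
Reagents that add atoms: none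
Why: A methylzirconocene species formed from Cp2ZrCl2 and AlMe3 adds CH3 and metal syn across the terminal C≡C of 9, methyl to the internal carbon and metal to the CH terminus, and exchange to aluminium gives the (E)-alkenylalane 13; the alkenyl group then passes through zinc to the palladium that has inserted into the C–I bond of 11, and reductive elimination forms the diene CH–CH bond with retention at both alkenes. The closest known reactions are the Negishi zirconium-catalysed carboalumination of terminal alkynes, conjugated diynes included, and the palladium-catalysed coupling of alkenylalanes with (E)-1-bromo-2-iodoethene. No ring closes and no stereocentre is created; the only stereochemical outcome is the E geometry of the C(CH3)=CH bond, fixed kinetically by the syn addition, together with the E geometry of CH=CHBr carried over from 11. The step needs terminal-over-internal alkyne selectivity, which the tetrasubstituted ring alkene and the neighbouring C(CH3)2 group provide by screening the inner triple bond, and C–I over C–Br selectivity, which the faster oxidative addition into the weaker C–I bond and the excess of 11 provide. The TBS ether is inert to AlMe3 under these conditions.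

Step 8
Reactants: 4 (4R)-4-[(tert-butyldimethylsilyl)oxy]-2,6,6-trimethylcyclohex-1-en-1-yl trifluoromethanesulfonate
Product: 15 methyl (4R)-4-[(tert-butyldimethylsilyl)oxy]-2,6,6-trimethylcyclohex-1-ene-1-carboxylate
Conditions: CO (1 atm), Pd(OAc)2 (cat.), PPh3, Et3N, MeOH/DMF, 60 °C
Reagents that add atoms: carbon monoxide, [C-]#[O+]; methanol, CO
Why: Palladium-catalysed methoxycarbonylation of the alkenyl triflate (oxidative addition, CO insertion, methanolysis of the acylpalladium) puts the one-carbon handle on the ring carbon that will become the vinyl-bearing oxirane carbon.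

Step 9
Reactants: 15 methyl (4R)-4-[(tert-butyldimethylsilyl)oxy]-2,6,6-trimethylcyclohex-1-ene-1-carboxylate
Product: 16 [(4R)-4-[(tert-butyldimethylsilyl)oxy]-2,6,6-trimethylcyclohex-1-en-1-yl]methanol
Conditions: iBu2AlH, CH2Cl2, −78 → 0 °C; aq. potassium sodium tartrate
Reagents that add atoms: none
Why: 1,2-Reduction of the conjugated ester by the aluminium hydride gives the primary allylic alcohol that will direct the epoxidation.

Step 10
Reactants: 16 [(4R)-4-[(tert-butyldimethylsilyl)oxy]-2,6,6-trimethylcyclohex-1-en-1-yl]methanol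
Product: 17 [(1R,4S,6R)-4-[(tert-butyldimethylsilyl)oxy]-2,2,6-trimethyl-7-oxabicyclo[4.1.0]heptan-1-yl]methanol
Conditions: Ti(OiPr)4 (cat.), D-(−)-diethyl tartrate, tBuOOH, 4 Å molecular sieves, CH2Cl2, −20 °C
Reagents that add atoms: tert-butyl hydroperoxide, CC(C)(C)OO
Why: Sharpless asymmetric epoxidation: allylic alkoxide and peroxide are held on the titanium tartrate, and the D-(−)-tartrate delivers oxygen to the alkene face opposite the C4 silyloxy group, a face the bulky silyl ether also favours, so both oxirane centres are set in one syn addition by reagent control reinforced by the substrate.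

Step 11
Reactants: 17 [(1R,4S,6R)-4-[(tert-butyldimethylsilyl)oxy]-2,2,6-trimethyl-7-oxabicyclo[4.1.0]heptan-1-yl]methanol
Product: 18 (1S,4S,6R)-4-[(tert-butyldimethylsilyl)oxy]-2,2,6-trimethyl-7-oxabicyclo[4.1.0]heptane-1-carbaldehyde
Conditions: Pr4N[RuO4] (cat.), N-methylmorpholine N-oxide, 4 Å molecular sieves, CH2Cl2, rt
Reagents that add atoms: none
Why: Ley–Griffith oxidation is neutral, so the acid-sensitive oxirane is kept, and the aldehyde has no α-hydrogen to epimerise.

Step 12
Reactants: 18 (1S,4S,6R)-4-[(tert-butyldimethylsilyl)oxy]-2,2,6-trimethyl-7-oxabicyclo[4.1.0]heptane-1-carbaldehyde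
Product: 19 tert-butyl{[(1R,3S,6R)-6-ethynyl-1,5,5-trimethyl-7-oxabicyclo[4.1.0]heptan-3-yl]oxy}dimethylsilane
Conditions: dimethyl (1-diazo-2-oxopropyl)phosphonate, K2CO3, MeOH, 0 °C → rt
Reagents that add atoms: dimethyl (1-diazo-2-oxopropyl)phosphonate, COP(=O)(OC)C(=[N+]=[N-])C(C)=O
Why: Ohira–Bestmann (Seyferth–Gilbert) homologation: the diazomethylphosphonate anion adds to the non-enolisable aldehyde and, after loss of phosphate and N2, a 1,2-shift of the alkylidene carbene gives the terminal alkyne with the quaternary oxirane carbon unchanged.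

Step 13
Reactants: 19 tert-butyl{[(1R,3S,6R)-6-ethynyl-1,5,5-trimethyl-7-oxabicyclo[4.1.0]heptan-3-yl]oxy}dimethylsilane
Product: 20 tert-butyldimethyl{[(1R,3S,6S)-1,5,5-trimethyl-6-[(E)-2-(tributylstannyl)ethenyl]-7-oxabicyclo[4.1.0]heptan-3-yl]oxy}silane
Conditions: Bu3SnH, PdCl2(PPh3)2 (cat.), THF, 0 °C
Reagents that add atoms: tributyltin hydride, CCCC[SnH](CCCC)CCCC
Why: Palladium-catalysed hydrostannation adds H and Sn syn, and the fully substituted carbon next to the alkyne forces tin onto the terminal carbon, giving the E alkenylstannane.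

Step 14
Reactants: 21 prop-2-ynoic acid (propiolic acid)
Product: 22 (2E)-2,3-dibromoprop-2-enoic acid
Conditions: Br2, CHCl3, 0 °C → rt, dark
Reagents that add atoms: bromine, BrBr
Why: Ionic anti addition of bromine across the alkyne puts the two bromine atoms trans, so the β-bromine is cis to the carboxyl group as the later lactonisation requires.

Step 15
Reactants: 22 (2E)-2,3-dibromoprop-2-enoic acid; 23 (2E)-3-methylpent-2-en-4-yn-1-ol
Product: 25 (5Z)-3-bromo-5-[(2E)-4-hydroxy-2-methylbut-2-en-1-ylidene]furan-2(5H)-one, via bromoenynoic acid 24 (not isolated)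
Conditions: PdCl2(PPh3)2 (cat.), CuI (cat.), Et3N, MeCN, rt
Reagents that add atoms: none
Why: Tandem Sonogashira coupling–lactonisation: the β C–Br bond, the more electrophilic and less hindered of the two, couples first, and the cis carboxylate then adds anti across the metal-activated alkyne in a 5-exo-dig closure, giving the Z ylidene butenolide and keeping the α-bromine for the next coupling.

Step 16
Reactants: 25 (5Z)-3-bromo-5-[(2E)-4-hydroxy-2-methylbut-2-en-1-ylidene]furan-2(5H)-one; 20 tert-butyldimethyl{[(1R,3S,6S)-1,5,5-trimethyl-6-[(E)-2-(tributylstannyl)ethenyl]-7-oxabicyclo[4.1.0]heptan-3-yl]oxy}silane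
Product: 26 (5Z)-3-{(E)-2-[(1S,4S,6R)-4-[(tert-butyldimethylsilyl)oxy]-2,2,6-trimethyl-7-oxabicyclo[4.1.0]heptan-1-yl]ethenyl}-5-[(2E)-4-hydroxy-2-methylbut-2-en-1-ylidene]furan-2(5H)-one
Conditions: Pd2(dba)3 (cat.), AsPh3, NMP, rt → 40 °C, dark
Reagents that add atoms: none
Why: Stille coupling at the only C(sp2)–Br bond keeps the E geometry of the stannane and the Z ylidene, under neutral conditions that the free allylic alcohol, the lactone and the fully substituted, slow-to-ionise vinyl oxirane should tolerate.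

Step 17
Reactants: 26 (5Z)-3-{(E)-2-[(1S,4S,6R)-4-[(tert-butyldimethylsilyl)oxy]-2,2,6-trimethyl-7-oxabicyclo[4.1.0]heptan-1-yl]ethenyl}-5-[(2E)-4-hydroxy-2-methylbut-2-en-1-ylidene]furan-2(5H)-one
Product: 27 (2E,4Z)-4-[4-{(E)-2-[(1S,4S,6R)-4-[(tert-butyldimethylsilyl)oxy]-2,2,6-trimethyl-7-oxabicyclo[4.1.0]heptan-1-yl]ethenyl}-5-oxofuran-2(5H)-ylidene]-3-methylbut-2-enal
Conditions: MnO2, CH2Cl2, rt
Reagents that add atoms: none
Why: MnO2 oxidises only the primary allylic alcohol to the conjugated aldehyde and leaves alkene geometry, oxirane and silyl ether alone.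

Step 18
Reactants: 28 dibromomethane
Product: 30 (dibromomethyl)tributylstannane, via dibromomethyllithium 29 (not isolated)
Conditions: LiN(iPr)2, THF/Et2O, −95 °C; then Bu3SnCl, −95 → −78 °C
Reagents that add atoms: tributyltin chloride, CCCC[Sn](Cl)(CCCC)CCCC
Why: Deprotonation of dibromomethane gives a carbenoid that is stable only at very low temperature and is trapped at tin (stannylation of an α-halo carbanion).

Step 19
Reactants: 27 (2E,4Z)-4-[4-{(E)-2-[(1S,4S,6R)-4-[(tert-butyldimethylsilyl)oxy]-2,2,6-trimethyl-7-oxabicyclo[4.1.0]heptan-1-yl]ethenyl}-5-oxofuran-2(5H)-ylidene]-3-methylbut-2-enal; 30 (dibromomethyl)tributylstannane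
Product: 31 (5Z)-3-{(E)-2-[(1S,4S,6R)-4-[(tert-butyldimethylsilyl)oxy]-2,2,6-trimethyl-7-oxabicyclo[4.1.0]heptan-1-yl]ethenyl}-5-[(2E,4E)-2-methyl-5-(tributylstannyl)penta-2,4-dien-1-ylidene]furan-2(5H)-one
Conditions: CrCl2, LiI, DMF/THF, rt, dark
Reagents that add atoms: none
Why: Hodgson stannyl-olefination (a Takai-type reaction): divalent chromium turns the gem-dihalide into a gem-dichromium species that adds only to the aldehyde, and anti-periplanar elimination from the less crowded adduct gives the E alkenylstannane; lactone, silyl ether and the remote oxirane are not expected to react.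

Step 20
Reactants: 14 {[(1R)-4-[(3E,5E)-6-bromo-3-methylhexa-3,5-dien-1-yn-1-yl]-3,5,5-trimethylcyclohex-3-en-1-yl]oxy}(tert-butyl)dimethylsilane; 31 (5Z)-3-{(E)-2-[(1S,4S,6R)-4-[(tert-butyldimethylsilyl)oxy]-2,2,6-trimethyl-7-oxabicyclo[4.1.0]heptan-1-yl]ethenyl}-5-[(2E,4E)-2-methyl-5-(tributylstannyl)penta-2,4-dien-1-ylidene]furan-2(5H)-one
Product: 32 (5Z)-3-{(E)-2-[(1S,4S,6R)-4-[(tert-butyldimethylsilyl)oxy]-2,2,6-trimethyl-7-oxabicyclo[4.1.0]heptan-1-yl]ethenyl}-5-[(2E,4E,6E,8E)-11-[(4R)-4-[(tert-butyldimethylsilyl)oxy]-2,6,6-trimethylcyclohex-1-en-1-yl]-2,9-dimethylundeca-2,4,6,8-tetraen-10-yn-1-ylidene]furan-2(5H)-one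
Conditions: Pd2(dba)3 (cat.), AsPh3, NMP, 40 °C, degassed, dark
Reagents that add atoms: none
Why: Stille coupling of the dienyl bromide with the dienylstannane forms the central CH–CH bond with retention at both partners under neutral, base-free conditions suited to the butenolide and the oxirane.

Step 21
Reactants: 32 (5Z)-3-{(E)-2-[(1S,4S,6R)-4-[(tert-butyldimethylsilyl)oxy]-2,2,6-trimethyl-7-oxabicyclo[4.1.0]heptan-1-yl]ethenyl}-5-[(2E,4E,6E,8E)-11-[(4R)-4-[(tert-butyldimethylsilyl)oxy]-2,6,6-trimethylcyclohex-1-en-1-yl]-2,9-dimethylundeca-2,4,6,8-tetraen-10-yn-1-ylidene]furan-2(5H)-one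
Product: 33 (5Z)-3-{(E)-2-[(1S,4S,6R)-4-hydroxy-2,2,6-trimethyl-7-oxabicyclo[4.1.0]heptan-1-yl]ethenyl}-5-[(2E,4E,6E,8E)-11-[(4R)-4-hydroxy-2,6,6-trimethylcyclohex-1-en-1-yl]-2,9-dimethylundeca-2,4,6,8-tetraen-10-yn-1-ylidene]furan-2(5H)-one (target)
Conditions: Bu4NF, AcOH (1:1), THF, rt, dark
Reagents that add atoms: none
Why: Fluoride-mediated desilylation of both secondary silyl ethers, buffered with acetic acid so that the base-sensitive ylidene butenolide and the acid-sensitive oxirane both survive; no stereocentre is involved.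

**Compound list**

1 | (4R,6R)-4-hydroxy-2,2,6-trimethylcyclohexan-1-one (actinol) | O=C1C(C)(C)C[C@H](O)C[C@H]1C | starting material
2 | (4R,6R)-4-[(tert-butyldimethylsilyl)oxy]-2,2,6-trimethylcyclohexan-1-one | O=C1C(C)(C)C[C@H](O[Si](C)(C)C(C)(C)C)C[C@H]1C | intermediate
3 | lithium enolate of 2 | CC1=C(O[Li])C(C)(C)C[C@H](O[Si](C)(C)C(C)(C)C)C1 | intermediate (not isolated)
4 | (4R)-4-[(tert-butyldimethylsilyl)oxy]-2,6,6-trimethylcyclohex-1-en-1-yl trifluoromethanesulfonate | CC1=C(OS(=O)(=O)C(F)(F)F)C(C)(C)C[C@H](O[Si](C)(C)C(C)(C)C)C1 | intermediate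
5 | 1,4-bis(trimethylsilyl)buta-1,3-diyne | C[Si](C)(C)C#CC#C[Si](C)(C)C | starting material
6 | lithium trimethylsilylbutadiynide | [Li]C#CC#C[Si](C)(C)C | intermediate (not isolated)
7 | buta-1,3-diyn-1-yl(trimethyl)silane | C#CC#C[Si](C)(C)C | intermediate
8 | tert-butyldimethyl{[(1R)-3,5,5-trimethyl-4-[4-(trimethylsilyl)buta-1,3-diyn-1-yl]cyclohex-3-en-1-yl]oxy}silane | CC1=C(C#CC#C[Si](C)(C)C)C(C)(C)C[C@H](O[Si](C)(C)C(C)(C)C)C1 | intermediate
9 | {[(1R)-4-(buta-1,3-diyn-1-yl)-3,5,5-trimethylcyclohex-3-en-1-yl]oxy}(tert-butyl)dimethylsilane | CC1=C(C#CC#C)C(C)(C)C[C@H](O[Si](C)(C)C(C)(C)C)C1 | intermediate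
10 | acetylene | C#C | starting material
11 | (E)-1-bromo-2-iodoethene | Br/C=C/I | intermediate
12 | trimethylaluminium | C[Al](C)C | starting material
13 | (E)-alkenyldimethylalane from 9 | CC1=C(C#C/C(C)=C/[Al](C)C)C(C)(C)C[C@H](O[Si](C)(C)C(C)(C)C)C1 | intermediate (not isolated)
14 | {[(1R)-4-[(3E,5E)-6-bromo-3-methylhexa-3,5-dien-1-yn-1-yl]-3,5,5-trimethylcyclohex-3-en-1-yl]oxy}(tert-butyl)dimethylsilane | CC1=C(C#C/C(C)=C/C=C/Br)C(C)(C)C[C@H](O[Si](C)(C)C(C)(C)C)C1 | intermediate
15 | methyl (4R)-4-[(tert-butyldimethylsilyl)oxy]-2,6,6-trimethylcyclohex-1-ene-1-carboxylate | CC1=C(C(=O)OC)C(C)(C)C[C@H](O[Si](C)(C)C(C)(C)C)C1 | intermediate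
16 | [(4R)-4-[(tert-butyldimethylsilyl)oxy]-2,6,6-trimethylcyclohex-1-en-1-yl]methanol | CC1=C(CO)C(C)(C)C[C@H](O[Si](C)(C)C(C)(C)C)C1 | intermediate
17 | [(1R,4S,6R)-4-[(tert-butyldimethylsilyl)oxy]-2,2,6-trimethyl-7-oxabicyclo[4.1.0]heptan-1-yl]methanol | OC[C@@]12O[C@]1(C)C[C@@H](O[Si](C)(C)C(C)(C)C)CC2(C)C | intermediate
18 | (1S,4S,6R)-4-[(tert-butyldimethylsilyl)oxy]-2,2,6-trimethyl-7-oxabicyclo[4.1.0]heptane-1-carbaldehyde | O=C[C@@]12O[C@]1(C)C[C@@H](O[Si](C)(C)C(C)(C)C)CC2(C)C | intermediate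
19 | tert-butyl{[(1R,3S,6R)-6-ethynyl-1,5,5-trimethyl-7-oxabicyclo[4.1.0]heptan-3-yl]oxy}dimethylsilane | C#C[C@@]12O[C@]1(C)C[C@@H](O[Si](C)(C)C(C)(C)C)CC2(C)C | intermediate
20 | tert-butyldimethyl{[(1R,3S,6S)-1,5,5-trimethyl-6-[(E)-2-(tributylstannyl)ethenyl]-7-oxabicyclo[4.1.0]heptan-3-yl]oxy}silane | CCCC[Sn](CCCC)(CCCC)/C=C/[C@@]12O[C@]1(C)C[C@@H](O[Si](C)(C)C(C)(C)C)CC2(C)C | intermediate
21 | prop-2-ynoic acid | C#CC(=O)O | starting material
22 | (2E)-2,3-dibromoprop-2-enoic acid | Br/C=C(/Br)C(=O)O | intermediate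
23 | (2E)-3-methylpent-2-en-4-yn-1-ol | C#C/C(C)=C/CO | starting material
24 | (2E,6E)-2-bromo-8-hydroxy-6-methylocta-2,6-dien-4-ynoic acid | OC/C=C(C)/C#C/C=C(/Br)C(=O)O | intermediate (not isolated)
25 | (5Z)-3-bromo-5-[(2E)-4-hydroxy-2-methylbut-2-en-1-ylidene]furan-2(5H)-one | OC/C=C(C)/C=C1C=C(Br)C(=O)O/1 | intermediate
26 | (5Z)-3-{(E)-2-[(1S,4S,6R)-4-[(tert-butyldimethylsilyl)oxy]-2,2,6-trimethyl-7-oxabicyclo[4.1.0]heptan-1-yl]ethenyl}-5-[(2E)-4-hydroxy-2-methylbut-2-en-1-ylidene]furan-2(5H)-one | OC/C=C(C)/C=C1C=C(/C=C/[C@@]23O[C@]2(C)C[C@@H](O[Si](C)(C)C(C)(C)C)CC3(C)C)C(=O)O/1 | intermediate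
27 | (2E,4Z)-4-[4-{(E)-2-[(1S,4S,6R)-4-[(tert-butyldimethylsilyl)oxy]-2,2,6-trimethyl-7-oxabicyclo[4.1.0]heptan-1-yl]ethenyl}-5-oxofuran-2(5H)-ylidene]-3-methylbut-2-enal | O=C/C=C(C)/C=C1C=C(/C=C/[C@@]23O[C@]2(C)C[C@@H](O[Si](C)(C)C(C)(C)C)CC3(C)C)C(=O)O/1 | intermediate
28 | dibromomethane | BrCBr | starting material
29 | dibromomethyllithium | [Li]C(Br)Br | intermediate (not isolated)
30 | (dibromomethyl)tributylstannane | CCCC[Sn](CCCC)(CCCC)C(Br)Br | intermediate
31 | (5Z)-3-{(E)-2-[(1S,4S,6R)-4-[(tert-butyldimethylsilyl)oxy]-2,2,6-trimethyl-7-oxabicyclo[4.1.0]heptan-1-yl]ethenyl}-5-[(2E,4E)-2-methyl-5-(tributylstannyl)penta-2,4-dien-1-ylidene]furan-2(5H)-one | CCCC[Sn](CCCC)(CCCC)/C=C/C=C(C)/C=C1C=C(/C=C/[C@@]23O[C@]2(C)C[C@@H](O[Si](C)(C)C(C)(C)C)CC3(C)C)C(=O)O/1 | intermediate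
32 | bis(tert-butyldimethylsilyl) ether of the target (full name in step 20) | CC1=C(C#C/C(C)=C/C=C/C=C/C=C(C)/C=C2C=C(/C=C/[C@@]34O[C@]3(C)C[C@@H](O[Si](C)(C)C(C)(C)C)CC4(C)C)C(=O)O/2)C(C)(C)C[C@H](O[Si](C)(C)C(C)(C)C)C1 | intermediate
33 | (5Z)-3-{(E)-2-[(1S,4S,6R)-4-hydroxy-2,2,6-trimethyl-7-oxabicyclo[4.1.0]heptan-1-yl]ethenyl}-5-[(2E,4E,6E,8E)-11-[(4R)-4-hydroxy-2,6,6-trimethylcyclohex-1-en-1-yl]-2,9-dimethylundeca-2,4,6,8-tetraen-10-yn-1-ylidene]furan-2(5H)-one | CC1=C(C#C/C(C)=C/C=C/C=C/C=C(C)/C=C2C=C(/C=C/[C@@]34O[C@]3(C)C[C@@H](O)CC4(C)C)C(=O)O/2)C(C)(C)C[C@H](O)C1 | target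

**Step count**

Total step count: 21.
Longest linear sequence: 13 steps (steps 1, 2, 8, 9, 10, 11, 12, 13, 16, 17, 19, 20, 21).

**Steps most likely to fail**

Step 19. Electron transfer from divalent chromium into the extended polyenal could open the oxirane that is conjugated with the aldehyde through the vinyl group and the butenolide, and the bulky gem-dimetal reagent could add slowly, leaving incomplete conversion or Z contamination. The fallback moves the stannyl olefination to a small aldehyde that has neither oxirane nor lactone and builds the butenolide last. It sets out from enynol 23. MnO2 oxidation would give (2E)-3-methylpent-2-en-4-ynal F1, and the same CrCl2/LiI olefination with 30 would give tributyl[(1E,3E)-4-methylhexa-1,3-dien-5-yn-1-yl]stannane F2. Copper-free Stille coupling of F2 with bromodienyne 14 would give tert-butyl{[(1R)-4-[(3E,5E,7E,9E)-3,10-dimethyldodeca-3,5,7,9-tetraene-1,11-diyn-1-yl]-3,5,5-trimethylcyclohex-3-en-1-yl]oxy}dimethylsilane F3. Its terminal alkyne would enter the Sonogashira–lactonisation with acid 22 to give (5Z)-3-bromo-5-[(2E,4E,6E,8E)-11-[(4R)-4-[(tert-butyldimethylsilyl)oxy]-2,6,6-trimethylcyclohex-1-en-1-yl]-2,9-dimethylundeca-2,4,6,8-tetraen-10-yn-1-ylidene]furan-2(5H)-one F4. Stille coupling of F4 with vinylstannane 20 comes back to the route at 32.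

Step 7. The acidic C–H of the conjugated diyne could be metalated by the aluminium reagent instead of being carbometalated, the terminal diyne could oligomerise, or the product bromide could couple a second time. The fallback takes the methyl-bearing E alkene ready-made from enynol 23 and sets out from triflate 4. Sonogashira coupling of 4 with 23 would give (2E)-5-[(4R)-4-[(tert-butyldimethylsilyl)oxy]-2,6,6-trimethylcyclohex-1-en-1-yl]-3-methylpent-2-en-4-yn-1-ol F5. MnO2 would give (2E)-5-[(4R)-4-[(tert-butyldimethylsilyl)oxy]-2,6,6-trimethylcyclohex-1-en-1-yl]-3-methylpent-2-en-4-ynal F6. Takai iodo-olefination (CHI3, CrCl2, THF) would give tert-butyl{[(1R)-4-[(3E,5E)-6-iodo-3-methylhexa-3,5-dien-1-yn-1-yl]-3,5,5-trimethylcyclohex-3-en-1-yl]oxy}dimethylsilane F7. F7 takes the place of 14 in the Stille coupling with 31, so the route is rejoined at 32.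

Step 20. Transmetalation from the electron-poor dienylstannane could be slow, so that protodestannylation, homocoupling, E/Z scrambling of the polyene or ionisation of the vinyl oxirane by zerovalent palladium compete. The fallback forms the central alkene by a Wittig reaction and sets out from 14 and 27. Stille hydroxymethylation of 14 with (tributylstannyl)methanol (Pd(PPh3)4, dioxane, 80 °C) would give (2E,4E)-7-[(4R)-4-[(tert-butyldimethylsilyl)oxy]-2,6,6-trimethylcyclohex-1-en-1-yl]-5-methylhepta-2,4-dien-6-yn-1-ol F8. PPh3·HBr in CH2Cl2 would give [(2E,4E)-7-[(4R)-4-[(tert-butyldimethylsilyl)oxy]-2,6,6-trimethylcyclohex-1-en-1-yl]-5-methylhepta-2,4-dien-6-yn-1-yl]triphenylphosphonium bromide F9. Condensation of its ylide (NaOMe, CH2Cl2, 0 °C) with aldehyde 27 would give 32. The new alkene is expected to form as an E/Z mixture that should equilibrate to E on standing in benzene in the dark.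

**Further compounds**

F1 | step 19 | (2E)-3-methylpent-2-en-4-ynal | C#C/C(C)=C/C=O
F2 | step 19 | tributyl[(1E,3E)-4-methylhexa-1,3-dien-5-yn-1-yl]stannane | C#C/C(C)=C/C=C/[Sn](CCCC)(CCCC)CCCC
F3 | step 19 | tert-butyl{[(1R)-4-[(3E,5E,7E,9E)-3,10-dimethyldodeca-3,5,7,9-tetraene-1,11-diyn-1-yl]-3,5,5-trimethylcyclohex-3-en-1-yl]oxy}dimethylsilane | CC1=C(C#C/C(C)=C/C=C/C=C/C=C(C)/C#C)C(C)(C)C[C@H](O[Si](C)(C)C(C)(C)C)C1
F4 | step 19 | (5Z)-3-bromo-5-[(2E,4E,6E,8E)-11-[(4R)-4-[(tert-butyldimethylsilyl)oxy]-2,6,6-trimethylcyclohex-1-en-1-yl]-2,9-dimethylundeca-2,4,6,8-tetraen-10-yn-1-ylidene]furan-2(5H)-one | CC1=C(C#C/C(C)=C/C=C/C=C/C=C(C)/C=C2C=C(Br)C(=O)O/2)C(C)(C)C[C@H](O[Si](C)(C)C(C)(C)C)C1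
F5 | step 7 | (2E)-5-[(4R)-4-[(tert-butyldimethylsilyl)oxy]-2,6,6-trimethylcyclohex-1-en-1-yl]-3-methylpent-2-en-4-yn-1-ol | CC1=C(C#C/C(C)=C/CO)C(C)(C)C[C@H](O[Si](C)(C)C(C)(C)C)C1
F6 | step 7 | (2E)-5-[(4R)-4-[(tert-butyldimethylsilyl)oxy]-2,6,6-trimethylcyclohex-1-en-1-yl]-3-methylpent-2-en-4-ynal | CC1=C(C#C/C(C)=C/C=O)C(C)(C)C[C@H](O[Si](C)(C)C(C)(C)C)C1
F7 | step 7 | tert-butyl{[(1R)-4-[(3E,5E)-6-iodo-3-methylhexa-3,5-dien-1-yn-1-yl]-3,5,5-trimethylcyclohex-3-en-1-yl]oxy}dimethylsilane | CC1=C(C#C/C(C)=C/C=C/I)C(C)(C)C[C@H](O[Si](C)(C)C(C)(C)C)C1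
F8 | step 20 | (2E,4E)-7-[(4R)-4-[(tert-butyldimethylsilyl)oxy]-2,6,6-trimethylcyclohex-1-en-1-yl]-5-methylhepta-2,4-dien-6-yn-1-ol | CC1=C(C#C/C(C)=C/C=C/CO)C(C)(C)C[C@H](O[Si](C)(C)C(C)(C)C)C1
F9 | step 20 | [(2E,4E)-7-[(4R)-4-[(tert-butyldimethylsilyl)oxy]-2,6,6-trimethylcyclohex-1-en-1-yl]-5-methylhepta-2,4-dien-6-yn-1-yl]triphenylphosphonium bromide | CC1=C(C#C/C(C)=C/C=C/C[P+](c2ccccc2)(c2ccccc2)c2ccccc2)C(C)(C)C[C@H](O[Si](C)(C)C(C)(C)C)C1.[Br-]
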